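**Retrosynthetic overview**
- The target, a 3,3''-biflavanone, is traced back by C2'' inversion of the 4-hydroxyphenyl unit (through its quinone methide) and O-debenzylation to the all-cis, pseudo-C2-symmetric (2S,3S,2''S,3''S) 4'''-O-benzyl biflavanone.
- Key disconnection: each benzo ring A (C4a, C5, C6, C7, C8, C8a) carries oxygen on C5 and C7, the 1,3-pattern of an acetoacetate-derived diene. Both rings are cut at C4a–C5 and C8–C8a, which leaves C4a=C8a as a bromo-enone in each ring of a 3,3'-linked bis(2-aryl-2,3-dihydropyran-4-one) and 1-methoxy-1,3-bis(trimethylsilyloxy)butadiene as the four-carbon partner.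
- The bis(dihydropyranone) already holds all four stereocentres. It is cut at O1–C6 and C2–C3 of each ring into 4-methoxybenzaldehyde, 4-(benzyloxy)benzaldehyde and a C8 bis(silyloxy)tetraene (two catalytic asymmetric hetero-Diels–Alder additions); the tetraene comes from oxidative enolate dimerisation of two molecules of 4-methoxybut-3-en-2-one.
- Ring order: pyranone ring C, pyranone ring C'', then rings A and A'' together; no stereocentre is formed in the key step.

Key step: step 7

Assumption: [CrCl(L)], the complex of trivalent chromium with L = the O,N,O-dianion of (1S,2R)-1-{[3-(1-adamantyl)-2-hydroxy-5-methylbenzylidene]amino}indan-2-ol, is taken to give the S configuration at the aryl-bearing carbon, by extension of its sense of induction with other aldehydes; were the first adduct antipodal, the (1R,2S) complex would be used throughout.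

**Step 1**
Reactants: 1 (E)-4-methoxybut-3-en-2-one (two molecules, joined at their methyl carbons)
Product: 3 (1E,7E)-1,8-dimethoxyocta-1,7-diene-3,6-dione, via lithium enolate 2 (not isolated)
Conditions: LDA (1.05 equiv), THF, −78 °C; then CuCl2 (1.1 equiv), DMF, −78 °C → rt
Reagents that add atoms: (E)-4-methoxybut-3-en-2-one (the second molecule of 1), CO/C=C/C(C)=O
Why: Kinetic deprotonation of the methyl group turns each of the two molecules of 1 into the cross-conjugated lithium enolate, and one-electron oxidation by CuCl2 joins two of these enolates at their methylene carbons (oxidative enolate dimerisation) to the symmetrical 1,4-diketone, which therefore holds the atoms of both molecules; no stereocentre is formed.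

**Step 2**
Reactants: 3 (1E,7E)-1,8-dimethoxyocta-1,7-diene-3,6-dione
Product: 4 (1E,3Z,5Z,7E)-1,8-dimethoxy-3,6-bis(triethylsilyloxy)octa-1,3,5,7-tetraene
Conditions: TESOTf (2.3 equiv), Et3N, Et2O, 0 °C
Reagents that add atoms: triethylsilyl trifluoromethanesulfonate, CC[Si](CC)(CC)OS(=O)(=O)C(F)(F)F
Why: Soft enolisation with a silyl triflate and a tertiary amine converts both ketones into their (Z)-silyl enol ethers (silyl dienol ether formation), which places each chain carbon trans to the methoxyvinyl arm so that both 1-methoxy-3-silyloxy diene units can reach the s-cis form; no stereocentre is formed.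

**Step 3**
Reactants: 4 the bis(silyloxy)tetraene; 5 4-methoxybenzaldehyde; 6 4-(benzyloxy)benzaldehyde
Product: 9 (2S,2'S,3S,3'S)-2'-[4-(benzyloxy)phenyl]-2-(4-methoxyphenyl)-2,2',3,3'-tetrahydro-4H,4'H-[3,3'-bipyran]-4,4'-dione (2,3-cis and 2',3'-cis), via mono-cycloadduct 7 (not isolated), via bis-cycloadduct 8 (not isolated)
Conditions: [CrCl(L)] (5 mol%), 4 Å MS, tBuOMe, rt, 5 (1.0 equiv) first, then 6 (1.5 equiv); then TFA, CH2Cl2, 0 °C
Reagents that add atoms: none
Why: Catalyst-controlled, endo-selective hetero-Diels–Alder addition of aldehydes to 1-methoxy-3-silyloxy dienes with a (Z)-4-substituent gives all-cis adducts, so the chromium catalyst should set C2/C3 and then C2'/C3' (all S, aryl endo and cis to the outward diene substituent); the first addition should be the faster one because it turns the remaining diene into a hindered, non-conjugated 4-alkyl diene, and TFA then ionises each anomeric methoxy group and releases both enones.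

**Step 4**
Reactants: 9 the bis(dihydropyranone)
Product: 10 (2S,2'S,3S,3'S)-2'-[4-(benzyloxy)phenyl]-5,5'-dibromo-2-(4-methoxyphenyl)-2,2',3,3'-tetrahydro-4H,4'H-[3,3'-bipyran]-4,4'-dione
Conditions: NBS (2.1 equiv), CH2Cl2, 0 °C → rt, dark
Reagents that add atoms: N-bromosuccinimide, O=C1CCC(=O)N1Br
Why: C5 of each vinylogous ester is its nucleophilic enol-ether carbon, so electrophilic bromination followed by loss of the C5 proton (α-halogenation of a β-alkoxy enone by addition–elimination) should give the bromo-enones under neutral conditions that leave C3–H and C3'–H untouched.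

**Step 5**
Reactants: 11 methyl acetoacetate
Product: 12 methyl 3-(trimethylsilyloxy)but-2-enoate (E/Z mixture)
Conditions: TMSCl, Et3N, pentane, rt
Reagents that add atoms: chlorotrimethylsilane, C[Si](C)(C)Cl
Why: O-silylation of the enolised β-keto ester under amine base (enol silylation) masks the ketone and prepares the γ-methyl group for deprotonation.

**Step 6**
Reactants: 12 methyl 3-(trimethylsilyloxy)but-2-enoate
Product: 14 (E)-1-methoxy-1,3-bis(trimethylsilyloxy)buta-1,3-diene, via lithium dienolate 13 (not isolated)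
Conditions: LDA, THF, −78 °C; then TMSCl, −78 → 0 °C
Reagents that add atoms: chlorotrimethylsilane, C[Si](C)(C)Cl
Why: LDA removes a γ-proton of the vinylogous carbonate to give the extended ester enolate, and O-silylation gives the 1,3-bis(silyloxy)diene (ketene silyl acetal formation), which is used at once.

**Step 7**
Reactants: 10 the dibromo bis(dihydropyranone); 14 (E)-1-methoxy-1,3-bis(trimethylsilyloxy)buta-1,3-diene (two molecules react, one per bromo-enone)
Product: 17 (2S,3S,2''S,3''S)-4'''-benzyloxy-5,7,5'',7''-tetrahydroxy-4'-methoxy-3,3''-biflavanone (2,3-cis and 2'',3''-cis), via double cycloadduct 15 (not isolated), via tetrakis(trimethylsilyl) ether 16 (not isolated)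
Conditions: 14 (6 equiv), toluene, 100 °C, sealed tube, Ar; then 1 M HCl, THF, 0 °C
Reagents that add atoms: (E)-1-methoxy-1,3-bis(trimethylsilyloxy)buta-1,3-diene (the second molecule of 14), C=C(O[Si](C)(C)C)/C=C(\OC)O[Si](C)(C)C
Why: Proposed new method: each bromo-enone C4a=C8a is polarised by the ring oxygen and the C4 carbonyl so that C8a is its electrophilic carbon, and the CH2 terminus of the ketene-acetal diene is its most nucleophilic one, so a normal-demand, strongly asynchronous [4+2] addition (in the limit a Mukaiyama–Michael addition at C8a followed by closure of the bromo-enolate carbon C4a onto the ketene-acetal carbon) should form C8–C8a and C4a–C5 and place the acetal carbon at C5, peri to C4=O. The closest known reaction type is the Diels–Alder/elimination benzannulation of 1,3-bis(silyloxy)- and 1,1-dialkoxy-3-silyloxy-buta-1,3-dienes with haloquinones and simple α-halo enones; a β-alkoxy α-bromo enone held in a dihydropyranone, and two of them in one molecule, has not been used. Each of the two new rings closes as a six-membered carbocycle by [4+2] cycloaddition onto the existing C4a=C8a bond. No lasting stereocentre is formed: 1,4-loss of methanol (C5–OMe with H-8, triggered by the bromosilane that appears once excess ketene acetal has taken up the first HBr) gives a 5,7-bis(silyloxy)cyclohexa-1,3-diene whose allylic Br-4a and neighbouring H-8a are lost as HBr with aromatisation as the driving force, so neither the face of addition nor the cis H-8a/Br-4a relationship matters. The step needs regioselectivity (CH2 to C8a, never to C4a) and ring closure at the acetal carbon in preference to displacement of bromide; the first is secured by the vinylogous-ester polarisation, the second by running the addition thermally without base or Lewis acid, which also leaves the enolisable C3–H and C3''–H of the cis rings alone. Dilute acid finally cleaves the four aryl silyl ethers of 16 to the free 5,7-phenols.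

**Step 8**
Reactants: 17 the 4'''-O-benzyl cis,cis-biflavanone
Product: 18 (2S,3S,2''S,3''S)-5,7,4''',5'',7''-pentahydroxy-4'-methoxy-3,3''-biflavanone
Conditions: H2 (1 atm), Pd/C (10 wt%), EtOAc–MeOH, rt
Reagents that add atoms: none
Why: Hydrogenolysis of the benzyl aryl ether on Pd/C should be far faster than reduction of the chelated aryl ketones or cleavage of the cyclic C2–O1 bonds, and the neutral medium leaves all four stereocentres alone.

**Step 9**
Reactants: 18 the cis,cis-pentahydroxy biflavanone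
Product: 20 (2S,3S,2''R,3''S)-5,7,4''',5'',7''-pentahydroxy-4'-methoxy-3,3''-biflavanone (2,3-cis and 2'',3''-trans; CNP0196568.4), via quinone methide 19 (not isolated)
Conditions: Et3N (5 equiv), MeOH–H2O 4:1, 40 °C, Ar; then evaporation
Reagents that add atoms: none
Why: The 4'''-phenoxide opens ring C'' by expelling the O1'' phenoxide to a p-quinone methide in which only C2'' has lost its configuration, and reversible oxa-Michael re-closure (retro-oxa-Michael/oxa-Michael epimerisation) should settle on the 2'',3''-trans (2''R) isomer with both ring substituents equatorial, C3'' being the controlling centre; the 4'-methoxy unit cannot form a quinone methide and the 7-phenoxides disfavour enolisation at C3 and C3'', so C2, C3 and C3'' should be kept.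

**Compound list**
1 | (E)-4-methoxybut-3-en-2-one | CO/C=C/C(C)=O | starting material
2 | lithium (E)-4-methoxybuta-1,3-dien-2-olate | C=C(O[Li])/C=C/OC | intermediate
3 | (1E,7E)-1,8-dimethoxyocta-1,7-diene-3,6-dione | CO/C=C/C(=O)CCC(=O)/C=C/OC | intermediate
4 | (1E,3Z,5Z,7E)-1,8-dimethoxy-3,6-bis(triethylsilyloxy)octa-1,3,5,7-tetraene | CO/C=C/C(O[Si](CC)(CC)CC)=C/C=C(O[Si](CC)(CC)CC)/C=C/OC | intermediate
5 | 4-methoxybenzaldehyde | COc1ccc(C=O)cc1 | starting material
6 | 4-(benzyloxy)benzaldehyde | O=Cc1ccc(OCc2ccccc2)cc1 | starting material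
7 | (2R,5S,6S)-2-methoxy-6-(4-methoxyphenyl)-5-[(1Z,3E)-4-methoxy-2-(triethylsilyloxy)buta-1,3-dienyl]-4-(triethylsilyloxy)-5,6-dihydro-2H-pyran (all-cis) | COc1ccc([C@H]2O[C@@H](OC)C=C(O[Si](CC)(CC)CC)[C@H]2/C=C(\O[Si](CC)(CC)CC)/C=C/OC)cc1 | intermediate
8 | (2R,2'R,5S,5'S,6S,6'S)-6'-[4-(benzyloxy)phenyl]-2,2'-dimethoxy-6-(4-methoxyphenyl)-4,4'-bis(triethylsilyloxy)-5,5',6,6'-tetrahydro-2H,2'H-5,5'-bipyran (both rings all-cis) | COc1ccc([C@H]2O[C@@H](OC)C=C(O[Si](CC)(CC)CC)[C@H]2[C@@H]2C(O[Si](CC)(CC)CC)=C[C@H](OC)O[C@@H]2c2ccc(OCc3ccccc3)cc2)cc1 | intermediate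
9 | (2S,2'S,3S,3'S)-2'-[4-(benzyloxy)phenyl]-2-(4-methoxyphenyl)-2,2',3,3'-tetrahydro-4H,4'H-[3,3'-bipyran]-4,4'-dione | COc1ccc([C@H]2OC=CC(=O)[C@H]2[C@@H]2C(=O)C=CO[C@@H]2c2ccc(OCc3ccccc3)cc2)cc1 | intermediate
10 | (2S,2'S,3S,3'S)-2'-[4-(benzyloxy)phenyl]-5,5'-dibromo-2-(4-methoxyphenyl)-2,2',3,3'-tetrahydro-4H,4'H-[3,3'-bipyran]-4,4'-dione | COc1ccc([C@H]2OC=C(Br)C(=O)[C@H]2[C@@H]2C(=O)C(Br)=CO[C@@H]2c2ccc(OCc3ccccc3)cc2)cc1 | intermediate
11 | methyl acetoacetate | COC(=O)CC(C)=O | starting material
12 | methyl 3-(trimethylsilyloxy)but-2-enoate (E/Z mixture) | COC(=O)C=C(C)O[Si](C)(C)C | intermediate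
13 | lithium 1-methoxy-3-(trimethylsilyloxy)buta-1,3-dien-1-olate | C=C(O[Si](C)(C)C)C=C(OC)O[Li] | intermediate
14 | (E)-1-methoxy-1,3-bis(trimethylsilyloxy)buta-1,3-diene | C=C(O[Si](C)(C)C)/C=C(\OC)O[Si](C)(C)C | intermediate
15 | double cycloadduct: in each half a 4a-bromo-5-methoxy-5,7-bis(trimethylsilyloxy)-4a,5,8,8a-tetrahydrochroman-4-one; C2, C3, C2'', C3'' as in 10, new centres C4a, C5, C8a unassigned | COc1ccc([C@H]2OC3CC(O[Si](C)(C)C)=CC(OC)(O[Si](C)(C)C)C3(Br)C(=O)[C@H]2[C@@H]2C(=O)C3(Br)C(OC)(O[Si](C)(C)C)C=C(O[Si](C)(C)C)CC3O[C@@H]2c2ccc(OCc3ccccc3)cc2)cc1 | intermediate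
16 | (2S,3S,2''S,3''S)-4'''-benzyloxy-4'-methoxy-5,7,5'',7''-tetrakis(trimethylsilyloxy)-3,3''-biflavanone | COc1ccc([C@H]2Oc3cc(O[Si](C)(C)C)cc(O[Si](C)(C)C)c3C(=O)[C@H]2[C@@H]2C(=O)c3c(O[Si](C)(C)C)cc(O[Si](C)(C)C)cc3O[C@@H]2c2ccc(OCc3ccccc3)cc2)cc1 | intermediate
17 | (2S,3S,2''S,3''S)-4'''-benzyloxy-5,7,5'',7''-tetrahydroxy-4'-methoxy-3,3''-biflavanone | COc1ccc([C@H]2Oc3cc(O)cc(O)c3C(=O)[C@H]2[C@@H]2C(=O)c3c(O)cc(O)cc3O[C@@H]2c2ccc(OCc3ccccc3)cc2)cc1 | intermediate
18 | (2S,3S,2''S,3''S)-5,7,4''',5'',7''-pentahydroxy-4'-methoxy-3,3''-biflavanone | COc1ccc([C@H]2Oc3cc(O)cc(O)c3C(=O)[C@H]2[C@@H]2C(=O)c3c(O)cc(O)cc3O[C@@H]2c2ccc(O)cc2)cc1 | intermediate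
19 | ring-C''-opened p-quinone methide: the cis-flavanone of unit 1 bearing at C3 a CH(C=quinone methide)–C(=O)–(2,4,6-trihydroxyphenyl) chain, C3'' retained | COc1ccc([C@H]2Oc3cc(O)cc(O)c3C(=O)[C@H]2[C@@H](C=C2C=CC(=O)C=C2)C(=O)c2c(O)cc(O)cc2O)cc1 | intermediate
20 | (2S,3S,2''R,3''S)-5,7,4''',5'',7''-pentahydroxy-4'-methoxy-3,3''-biflavanone (CNP0196568.4) | COc1ccc([C@H]2Oc3cc(O)cc(O)c3C(=O)[C@H]2[C@@H]2C(=O)c3c(O)cc(O)cc3O[C@H]2c2ccc(O)cc2)cc1 | target

**Step count**
Total: 9 steps. Longest linear sequence: 7 steps (steps 1–4, 7–9); steps 5 and 6 form the diene branch.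

**Steps most likely to fail**

1. Step 7 (the proposed new method). The β-alkoxy bromo-enone may be too weak a dienophile, so that the diene decomposes before it adds. If the first C–C bond forms alone, the intermediate may close by displacement of bromide (five-membered ring) or lose bromine reductively instead of closing at the acetal carbon. Fallback with known sulfoxide-activated cycloaddition and thermal syn-elimination: it sets out from 9. Electrophilic sulfenylation at C5 and C5' with PhSCl (CH2Cl2, −78 °C) should give the 5,5'-bis(phenylthio) bis(dihydropyranone) F1. mCPBA (2 equiv, CH2Cl2, −78 °C) should give the 5,5'-bis(phenylsulfinyl) bis(dihydropyranone) F2 as a mixture at sulfur. Heating F2 with 14 in toluene should give the double sulfinyl cycloadduct F3, in which each sulfinyl group on C4a is cis to H-8a as a result of suprafacial addition and leaves as benzenesulfenic acid by syn-elimination. Loss of methanol then gives 16, and dilute acid brings the route back at 17.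

2. Step 3. The two aldehydes may not be differentiated: if the second diene of 4 reacts at a rate close to the first, symmetrical bis-adducts dilute the mixed one. The second cycloaddition also takes place next to existing stereocentres, and a mismatched pairing would erode facial selectivity or stall the addition. Fallback that differentiates the two halves by constitution: it sets out from 3. One equivalent of LiN(SiMe3)2 (THF, −78 °C) should give the lithium mono-enolate F4, and TESCl the mono(silyl dienol ether) F5. Addition of 5 with [CrCl(L)] should give the all-cis cycloadduct F6, and TFA the keto-dihydropyranone (2S,3S)-3-[(E)-4-methoxy-2-oxobut-3-enyl]-2-(4-methoxyphenyl)-2,3-dihydro-4H-pyran-4-one F7, which can be purified. Kinetic deprotonation of the side-chain CH2 of F7 (LiN(SiMe3)2, −78 °C) should give the lithium enolate F8, and TESCl the silyl dienol ether F9. A second chromium-catalysed addition, now of 6, should give the cycloadduct F10, and TFA brings the route back at 9.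

3. Step 9. The epimerisation may not stay at C2'': enolisation at C3 or C3'' with ring opening to chalcones would scramble C2, C3 or C3'', or the equilibrium may stop at a cis/trans mixture at C2''. Fallback that changes the ionisation state of the A rings, so that only the 4'''-phenol can ionise and the leaving O1'' phenol is neutral: it sets out from 17. TBSCl and imidazole (DMF, 0 °C) should silylate only the non-chelated 7- and 7''-hydroxyls to give the 7,7''-bis-O-TBS ether F11. Hydrogenolysis (H2, Pd/C, EtOAc) should give the 4'''-phenol F12. Et3N in DMF at 40 °C should open ring C'' to the silylated quinone methide F13 and re-close it to the 2'',3''-trans bis-silyl ether F14. HF·pyridine (THF, 0 °C) then removes both silyl groups and the route comes back at 20.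

**Further compounds**
F1 | step 7 | (2S,2'S,3S,3'S)-2'-[4-(benzyloxy)phenyl]-2-(4-methoxyphenyl)-5,5'-bis(phenylthio)-2,2',3,3'-tetrahydro-4H,4'H-[3,3'-bipyran]-4,4'-dione | COc1ccc([C@H]2OC=C(Sc3ccccc3)C(=O)[C@H]2[C@@H]2C(=O)C(Sc3ccccc3)=CO[C@@H]2c2ccc(OCc3ccccc3)cc2)cc1
F2 | step 7 | the corresponding 5,5'-bis(phenylsulfinyl) compound (mixture at sulfur) | COc1ccc([C@H]2OC=C(S(=O)c3ccccc3)C(=O)[C@H]2[C@@H]2C(=O)C(S(=O)c3ccccc3)=CO[C@@H]2c2ccc(OCc3ccccc3)cc2)cc1
F3 | step 7 | double cycloadduct of F2 with 14 (4a-phenylsulfinyl analogue of 15; new centres unassigned) | COc1ccc([C@H]2OC3CC(O[Si](C)(C)C)=CC(OC)(O[Si](C)(C)C)C3(S(=O)c3ccccc3)C(=O)[C@H]2[C@@H]2C(=O)C3(S(=O)c4ccccc4)C(OC)(O[Si](C)(C)C)C=C(O[Si](C)(C)C)CC3O[C@@H]2c2ccc(OCc3ccccc3)cc2)cc1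
F4 | step 3 | lithium mono-enolate of 3 | CO/C=C/C(O[Li])=C/CC(=O)/C=C/OC
F5 | step 3 | (1E,5Z,7E)-1,8-dimethoxy-6-(triethylsilyloxy)octa-1,5,7-trien-3-one | CO/C=C/C(O[Si](CC)(CC)CC)=C/CC(=O)/C=C/OC
F6 | step 3 | (2R,5S,6S)-2-methoxy-5-[(E)-4-methoxy-2-oxobut-3-enyl]-6-(4-methoxyphenyl)-4-(triethylsilyloxy)-5,6-dihydro-2H-pyran (all-cis) | COc1ccc([C@H]2O[C@@H](OC)C=C(O[Si](CC)(CC)CC)[C@H]2CC(=O)/C=C/OC)cc1
F7 | step 3 | (2S,3S)-3-[(E)-4-methoxy-2-oxobut-3-enyl]-2-(4-methoxyphenyl)-2,3-dihydro-4H-pyran-4-one | COc1ccc([C@H]2OC=CC(=O)[C@H]2CC(=O)/C=C/OC)cc1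
F8 | step 3 | lithium (Z)-enolate of the side-chain ketone of F7 | COc1ccc([C@H]2OC=CC(=O)[C@H]2/C=C(\O[Li])/C=C/OC)cc1
F9 | step 3 | (2S,3S)-3-[(1Z,3E)-4-methoxy-2-(triethylsilyloxy)buta-1,3-dienyl]-2-(4-methoxyphenyl)-2,3-dihydro-4H-pyran-4-one | COc1ccc([C@H]2OC=CC(=O)[C@H]2/C=C(\O[Si](CC)(CC)CC)/C=C/OC)cc1
F10 | step 3 | cycloadduct of F9 with 6: the dihydropyranone of F7 carrying at C3 an all-cis 6-[4-(benzyloxy)phenyl]-2-methoxy-4-(triethylsilyloxy)-5,6-dihydro-2H-pyran-5-yl group | COc1ccc([C@H]2OC=CC(=O)[C@H]2[C@@H]2C(O[Si](CC)(CC)CC)=C[C@H](OC)O[C@@H]2c2ccc(OCc3ccccc3)cc2)cc1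
F11 | step 9 | 7,7''-bis-O-(tert-butyldimethylsilyl) ether of 17 | COc1ccc([C@H]2Oc3cc(O[Si](C)(C)C(C)(C)C)cc(O)c3C(=O)[C@H]2[C@@H]2C(=O)c3c(O)cc(O[Si](C)(C)C(C)(C)C)cc3O[C@@H]2c2ccc(OCc3ccccc3)cc2)cc1
F12 | step 9 | 7,7''-bis-O-(tert-butyldimethylsilyl) ether of 18 | COc1ccc([C@H]2Oc3cc(O[Si](C)(C)C(C)(C)C)cc(O)c3C(=O)[C@H]2[C@@H]2C(=O)c3c(O)cc(O[Si](C)(C)C(C)(C)C)cc3O[C@@H]2c2ccc(O)cc2)cc1
F13 | step 9 | ring-C''-opened p-quinone methide of F12 (not isolated) | COc1ccc([C@H]2Oc3cc(O[Si](C)(C)C(C)(C)C)cc(O)c3C(=O)[C@H]2[C@@H](C=C2C=CC(=O)C=C2)C(=O)c2c(O)cc(O[Si](C)(C)C(C)(C)C)cc2O)cc1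
F14 | step 9 | 7,7''-bis-O-(tert-butyldimethylsilyl) ether of 20 (2S,3S,2''R,3''S) | COc1ccc([C@H]2Oc3cc(O[Si](C)(C)C(C)(C)C)cc(O)c3C(=O)[C@H]2[C@@H]2C(=O)c3c(O)cc(O[Si](C)(C)C(C)(C)C)cc3O[C@H]2c2ccc(O)cc2)cc1
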